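The disconnection on which everything rests is the C1–C9b bond of ring C (rings C/D in dibenzofuran numbering). Ring C carries three contiguous oxygens (C1, C2, C3) and a single C4–H beside the furan-bearing carbon C4a. That is the pattern a squarate-derived 2,3-dialkoxycyclobutenone imprints when it ring-expands onto the C2–C3 bond of a benzofuran. One thermal operation forms C1–C9b, closes ring C and delivers C1–OH as the only free phenol, with C2–O and C3–O kept as isopropyl ethers. The precursor is racemic 4-(4,6-dimethoxybenzofuran-2-yl)-2,3-diisopropoxycyclobut-2-enone. Ring B then arrives by SNAr on a difluoro dialdehyde, and the dioxin is closed by Ullmann etherification only after ring B is electron-rich.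

Key step: step 6

Remark on the chemistry: ring A = pendant 3,5-dihydroxyphenoxy ring, ring B = aryloxy-bearing benzene of the dioxin with positions b1 (O–ring A), b2 (OH), b3 (H), b4 (OH), b5 (O–C1), b6 (O–C2), ring C = central benzene, ring D = outer benzene of the dibenzofuran; the target and the key-step pair were checked atom by atom and needed no correction.

Step 1
Reactants: 1 4,6-dimethoxybenzofuran-3(2H)-one
Product: 3 4,6-dimethoxybenzofuran, via dihydrobenzofuranol 2 (not isolated)
Conditions: NaBH4, MeOH/THF, 0 °C → rt; then 2 M HCl, rt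
Reagents that add atoms: none
Why: NaBH4 reduction of the aryl ketone gives benzylic alcohol 2 as a racemate (its stereocentre is destroyed at once) and acid-promoted E1 dehydration through the ortho/para-methoxy-stabilised benzylic cation aromatises the furan, the standard benzofuranone-to-benzofuran sequence.

Step 2
Reactants: 3 4,6-dimethoxybenzofuran
Product: 5 tributyl(4,6-dimethoxybenzofuran-2-yl)stannane, via aryllithium 4 (not isolated)
Conditions: n-BuLi, THF, −78 °C; then Bu3SnCl, −78 °C → rt
Reagents that add atoms: tributyltin chloride CCCC[Sn](Cl)(CCCC)CCCC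
Why: Lithiation–stannylation: C2–H is the most acidic position of a benzofuran, so n-BuLi at −78 °C removes it selectively over the methoxy-flanked ring positions and the aryllithium is quenched at tin.

Step 3
Reactants: 6 diisopropyl squarate
Product: 7 racemic 4-hydroxy-2,3-diisopropoxycyclobut-2-en-1-one
Conditions: LiAlH(OtBu)3, THF, −78 → −20 °C; then H2O, 0 °C
Reagents that add atoms: none
Why: Mono 1,2-reduction of a squarate with the bulky, mild hydride LiAlH(OtBu)3 stops at vinylogous ester 7 because the remaining carbonyl is deactivated, the new carbinol centre arising as a racemate that is of no consequence.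

Step 4
Reactants: 7 racemic 4-hydroxy-2,3-diisopropoxycyclobut-2-en-1-one
Product: 8 racemic 4-chloro-2,3-diisopropoxycyclobut-2-en-1-one
Conditions: PPh3, CCl4, CH2Cl2, 0 °C → rt; rapid cold filtration through silica, used at once
Reagents that add atoms: carbon tetrachloride ClC(Cl)(Cl)Cl
Why: Appel chlorination exchanges the secondary hydroxyl for chloride under neutral conditions, avoiding the acid that would make 7 lose isopropanol, and delivers the activated (allylic, α-keto) racemic chloride of the kind used in 4-chlorocyclobutenone cross-coupling.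

Step 5
Reactants: 5 tributyl(4,6-dimethoxybenzofuran-2-yl)stannane; 8 racemic 4-chloro-2,3-diisopropoxycyclobut-2-en-1-one
Product: 9 racemic 4-(4,6-dimethoxybenzofuran-2-yl)-2,3-diisopropoxycyclobut-2-en-1-one
Conditions: PdCl2(PhCN)2 (5 mol %), tri(2-furyl)phosphine (10 mol %), 1,4-dioxane, 50 °C, Ar
Reagents that add atoms: none
Why: Stille coupling of a 4-chlorocyclobutenone with a 2-stannyl heteroarene: zerovalent palladium inserts into the activated C4–Cl bond and the weakly donating furylphosphine accelerates Sn-to-Pd transfer, so the C4–aryl bond forms at 50 °C, below the ring-opening temperature, the C4 stereocentre being racemic and destroyed in step 6.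

Step 6
Reactants: 9 racemic 4-(4,6-dimethoxybenzofuran-2-yl)-2,3-diisopropoxycyclobut-2-en-1-one
Product: 11 2,3-diisopropoxy-7,9-dimethoxydibenzofuran-1-ol, via dienylketene 10 (not isolated)
Conditions: toluene (0.02 M, degassed), 110 °C, Ar
Reagents that add atoms: none
Why: Heating cleaves the cyclobutenone C1–C4 bond by thermal four-electron conrotatory ring opening to dienylketene 10, whose ketene carbon bonds to benzofuran C3 in a thermal six-electron disrotatory electrocyclisation, and the resulting cyclohexadienone tautomerises to the phenol. The closest known reaction type is the thermal ring expansion of 4-aryl- and 4-heteroaryl-cyclobut-2-enones to annulated phenols (cyclobutenone benzannulation). Ring C is closed by this 6π electrocyclic closure, which forms only the C1–C9b bond of a six-membered carbocycle. No stereocentre is created, and the racemic sp3 carbon of 9 becomes the aromatic C4–H. Regiochemistry is secured because benzofuran C3 is the only carbon ortho to the point of attachment, and because ring opening is reversible the ketene isomer with the aryl group turned outward returns to 9 until the inward isomer cyclises. The step needs chemoselectivity for cyclisation over ketene dimerisation or trapping, which dilute, degassed, nucleophile-free conditions secure, and it should deliver C1–OH free with the C2 and C3 oxygens as isopropyl ethers.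

Step 7
Reactants: 12 5-bromo-2,4-difluorobenzaldehyde
Product: 13 4,6-difluoroisophthalaldehyde
Conditions: Pd(OAc)2 (1 mol %), di(1-adamantyl)-n-butylphosphine (3 mol %), TMEDA, CO/H2 (1:1, 5 bar), toluene, 100 °C
Reagents that add atoms: carbon monoxide [C-]#[O+]
Why: Palladium-catalysed reductive carbonylation (formylation) of an aryl bromide with CO/H2, in which the electron-poor C–Br bond adds readily to zerovalent palladium and the formyl group already present is a spectator.

Step 8
Reactants: 13 4,6-difluoroisophthalaldehyde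
Product: 14 5-bromo-4,6-difluoroisophthalaldehyde
Conditions: NBS, conc. H2SO4, 60 °C
Reagents that add atoms: N-bromosuccinimide O=C1CCC(=O)N1Br
Why: Electrophilic aromatic bromination with NBS in H2SO4, the method of choice for deactivated arenes, goes to C5 because it is the only position meta to both formyl groups and ortho to both fluorines.

Step 9
Reactants: 11 2,3-diisopropoxy-7,9-dimethoxydibenzofuran-1-ol; 14 5-bromo-4,6-difluoroisophthalaldehyde (2.5 equiv)
Product: 15 5-bromo-4-[(2,3-diisopropoxy-7,9-dimethoxydibenzofuran-1-yl)oxy]-6-fluoroisophthalaldehyde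
Conditions: Cs2CO3, DMF, 0 °C → rt, Ar; excess 14 recovered
Reagents that add atoms: none
Why: SNAr (addition–elimination): the C1 phenoxide, the only free hydroxyl of 11, displaces one of the two equivalent fluorides that are each activated by an ortho and a para formyl group, the excess of symmetric 14 preventing double substitution and the isopropyl caps on C2–O/C3–O ruling out any Smiles migration.

Step 10
Reactants: 15 5-bromo-4-[(2,3-diisopropoxy-7,9-dimethoxydibenzofuran-1-yl)oxy]-6-fluoroisophthalaldehyde; 16 3,5-dimethoxyphenol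
Product: 17 5-bromo-4-[(2,3-diisopropoxy-7,9-dimethoxydibenzofuran-1-yl)oxy]-6-(3,5-dimethoxyphenoxy)isophthalaldehyde
Conditions: K2CO3, DMF, 60 °C
Reagents that add atoms: none
Why: A second SNAr with the unhindered phenoxide of 16 at the remaining formyl-activated C–F bond installs ring A, fluoride being displaced far faster than either aryloxy group so that the diaryl ethers do not exchange.

Step 11
Reactants: 17 5-bromo-4-[(2,3-diisopropoxy-7,9-dimethoxydibenzofuran-1-yl)oxy]-6-(3,5-dimethoxyphenoxy)isophthalaldehyde
Product: 19 5-bromo-4-[(2,3-diisopropoxy-7,9-dimethoxydibenzofuran-1-yl)oxy]-6-(3,5-dimethoxyphenoxy)benzene-1,3-diol, via bis(formate) 18 (not isolated)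
Conditions: mCPBA (3 equiv), CH2Cl2, 0 °C → rt; then K2CO3, MeOH, rt
Reagents that add atoms: meta-chloroperoxybenzoic acid O=C(OO)c1cccc(Cl)c1
Why: Baeyer–Villiger (Dakin-type) oxidation: each formyl group has ortho and para aryloxy donors, so the electron-rich aryl migrates to give bis(formate) 18, and mild methanolysis then unveils the two ring B phenols, converting the SNAr-activating groups into the b2 and b4 oxygens.

Step 12
Reactants: 19 5-bromo-4-[(2,3-diisopropoxy-7,9-dimethoxydibenzofuran-1-yl)oxy]-6-(3,5-dimethoxyphenoxy)benzene-1,3-diol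
Product: 20 1-[2-bromo-3-(3,5-dimethoxyphenoxy)-4,6-dimethoxyphenoxy]-2,3-diisopropoxy-7,9-dimethoxydibenzofuran
Conditions: MeI, K2CO3, DMF, rt
Reagents that add atoms: iodomethane CI
Why: Williamson ether synthesis caps both ring B phenols as methyl ethers so that only the ring C catechol will be nucleophilic in the ring closure, the methyls leaving with the others in the last step.

Step 13
Reactants: 20 1-[2-bromo-3-(3,5-dimethoxyphenoxy)-4,6-dimethoxyphenoxy]-2,3-diisopropoxy-7,9-dimethoxydibenzofuran
Product: 21 1-[2-bromo-3-(3,5-dimethoxyphenoxy)-4,6-dimethoxyphenoxy]-7,9-dimethoxydibenzofuran-2,3-diol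
Conditions: BCl3, CH2Cl2, −78 → 0 °C; then H2O
Reagents that add atoms: none
Why: BCl3 dealkylates isopropyl aryl ethers at low temperature by a Lewis acid-assisted SN1-type cleavage while leaving aryl methyl ethers, diaryl ethers and the aryl bromide untouched, releasing the C2 and C3 hydroxyls.

Step 14
Reactants: 21 1-[2-bromo-3-(3,5-dimethoxyphenoxy)-4,6-dimethoxyphenoxy]-7,9-dimethoxydibenzofuran-2,3-diol
Product: 22 dioxin-closed hexa-O-methyl ether of the target (free C3–OH on ring C)
Conditions: CuI (30 mol %), N,N-dimethylglycine (60 mol %), Cs2CO3, 1,4-dioxane (0.01 M), 100 °C, Ar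
Reagents that add atoms: none
Why: Intramolecular copper-catalysed Ullmann diaryl ether synthesis: the C2 phenoxide closes the six-membered dioxin onto the ring B bromide (C3–O could only form a seven-membered ring), and since ring B is now electron-rich no Smiles rearrangement can invert the dioxin orientation.

Step 15
Reactants: 22 dioxin-closed hexa-O-methyl ether of the target (free C3–OH on ring C)
Product: 23 target CNP0256302.0
Conditions: BBr3 (15 equiv), CH2Cl2, −78 °C → rt; then MeOH, H2O, Ar
Reagents that add atoms: none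
Why: Exhaustive BBr3 cleavage of the six aryl methyl ethers (Lewis acid-assisted SN2 demethylation by bromide) releases all phenols, while diaryl ether, dioxin and furan C–O bonds are inert to BBr3.

Compound list
1 | 4,6-dimethoxybenzofuran-3(2H)-one | COc1cc(OC)c2C(=O)COc2c1 | starting material
2 | racemic 4,6-dimethoxy-2,3-dihydrobenzofuran-3-ol | COc1cc(OC)c2C(O)COc2c1 | intermediate
3 | 4,6-dimethoxybenzofuran | COc1cc(OC)c2ccoc2c1 | intermediate
4 | (4,6-dimethoxybenzofuran-2-yl)lithium | [Li]c1cc2c(OC)cc(OC)cc2o1 | intermediate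
5 | tributyl(4,6-dimethoxybenzofuran-2-yl)stannane | CCCC[Sn](CCCC)(CCCC)c1cc2c(OC)cc(OC)cc2o1 | intermediate
6 | diisopropyl squarate | CC(C)OC1=C(OC(C)C)C(=O)C1=O | starting material
7 | racemic 4-hydroxy-2,3-diisopropoxycyclobut-2-en-1-one | CC(C)OC1=C(OC(C)C)C(O)C1=O | intermediate
8 | racemic 4-chloro-2,3-diisopropoxycyclobut-2-en-1-one | CC(C)OC1=C(OC(C)C)C(Cl)C1=O | intermediate
9 | racemic 4-(4,6-dimethoxybenzofuran-2-yl)-2,3-diisopropoxycyclobut-2-en-1-one | CC(C)OC1=C(OC(C)C)C(c2cc3c(OC)cc(OC)cc3o2)C1=O | intermediate
10 | (E)-4-(4,6-dimethoxybenzofuran-2-yl)-2,3-diisopropoxybuta-1,3-dien-1-one (dienylketene, aryl cis to the ketene carbon) | O=C=C(OC(C)C)/C(OC(C)C)=C\c1cc2c(OC)cc(OC)cc2o1 | intermediate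
11 | 2,3-diisopropoxy-7,9-dimethoxydibenzofuran-1-ol | CC(C)Oc1cc2oc3cc(OC)cc(OC)c3c2c(O)c1OC(C)C | intermediate
12 | 5-bromo-2,4-difluorobenzaldehyde | O=Cc1cc(Br)c(F)cc1F | starting material
13 | 4,6-difluoroisophthalaldehyde | O=Cc1cc(C=O)c(F)cc1F | intermediate
14 | 5-bromo-4,6-difluoroisophthalaldehyde | O=Cc1cc(C=O)c(F)c(Br)c1F | intermediate
15 | 5-bromo-4-[(2,3-diisopropoxy-7,9-dimethoxydibenzofuran-1-yl)oxy]-6-fluoroisophthalaldehyde | O=Cc1cc(C=O)c(Oc2c(OC(C)C)c(OC(C)C)cc3oc4cc(OC)cc(OC)c4c23)c(Br)c1F | intermediate
16 | 3,5-dimethoxyphenol | COc1cc(O)cc(OC)c1 | starting material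
17 | 5-bromo-4-[(2,3-diisopropoxy-7,9-dimethoxydibenzofuran-1-yl)oxy]-6-(3,5-dimethoxyphenoxy)isophthalaldehyde | O=Cc1cc(C=O)c(Oc2c(OC(C)C)c(OC(C)C)cc3oc4cc(OC)cc(OC)c4c23)c(Br)c1Oc1cc(OC)cc(OC)c1 | intermediate
18 | 5-bromo-4-[(2,3-diisopropoxy-7,9-dimethoxydibenzofuran-1-yl)oxy]-6-(3,5-dimethoxyphenoxy)-1,3-phenylene diformate | O=COc1cc(OC=O)c(Oc2c(OC(C)C)c(OC(C)C)cc3oc4cc(OC)cc(OC)c4c23)c(Br)c1Oc1cc(OC)cc(OC)c1 | intermediate
19 | 5-bromo-4-[(2,3-diisopropoxy-7,9-dimethoxydibenzofuran-1-yl)oxy]-6-(3,5-dimethoxyphenoxy)benzene-1,3-diol | Oc1cc(O)c(Oc2c(OC(C)C)c(OC(C)C)cc3oc4cc(OC)cc(OC)c4c23)c(Br)c1Oc1cc(OC)cc(OC)c1 | intermediate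
20 | 1-[2-bromo-3-(3,5-dimethoxyphenoxy)-4,6-dimethoxyphenoxy]-2,3-diisopropoxy-7,9-dimethoxydibenzofuran | COc1cc(OC)c(Oc2c(OC(C)C)c(OC(C)C)cc3oc4cc(OC)cc(OC)c4c23)c(Br)c1Oc1cc(OC)cc(OC)c1 | intermediate
21 | 1-[2-bromo-3-(3,5-dimethoxyphenoxy)-4,6-dimethoxyphenoxy]-7,9-dimethoxydibenzofuran-2,3-diol | COc1cc(OC)c(Oc2c(O)c(O)cc3oc4cc(OC)cc(OC)c4c23)c(Br)c1Oc1cc(OC)cc(OC)c1 | intermediate
22 | dioxin-closed hexa-O-methyl ether of the target: ring B bridges O–C1 (at b5) and O–C2 (at b6) of the dibenzofuran and carries 3,5-dimethoxyphenoxy at b1 and OMe at b2 and b4; OMe at C7 and C9; free OH at C3 | COc1cc(OC)cc(Oc2c(OC)cc(OC)c3c2Oc2c(O)cc4oc5cc(OC)cc(OC)c5c4c2O3)c1 | intermediate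
23 | target CNP0256302.0: as 22 with all six methyl ethers replaced by OH (no stereocentres) | Oc1cc(O)cc(Oc2c(O)cc(O)c3c2Oc2c(O)cc4oc5cc(O)cc(O)c5c4c2O3)c1 | target

Total step count: 15. Longest linear sequence: 11 steps (steps 1, 2, 5, 6, 9, 10, 11, 12, 13, 14, 15; the squarate branch through steps 3 and 4 is equally long).

Steps most likely to fail

1. Step 4. What may go wrong: ionisation of the allylic chloride assisted by the neighbouring enol ether, chloride return at the alkoxy-bearing carbon and loss of isopropyl chloride, so that the electrophile decays to a cyclobutenedione before it can couple. Fallback, setting out from 4 and 6 and returning at 9 (7, 8 and 5 are bypassed): aryllithium 4 is added to squarate 6 in THF at −78 °C (1,2-addition) to give racemic 4-(4,6-dimethoxybenzofuran-2-yl)-4-hydroxy-2,3-diisopropoxycyclobut-2-en-1-one F1. The tertiary hydroxyl is then removed by ionic hydrogenation (Et3SiH, BF3·OEt2, CH2Cl2, −78 °C), hydride being expected to capture the benzofuranyl-stabilised cation at C4 to give 9.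

2. Step 14. What may go wrong: slow oxidative addition at a bromide flanked by two aryloxy groups, so that protodebromination and oxidative loss of the catechol outrun ring closure. Fallback, setting out from 20 and returning at 22 (21 is bypassed): the electrophile is changed. Bromine–lithium exchange on 20 (n-BuLi, THF, −78 °C) and quenching with I2 should give 1-[2-iodo-3-(3,5-dimethoxyphenoxy)-4,6-dimethoxyphenoxy]-2,3-diisopropoxy-7,9-dimethoxydibenzofuran F2. BCl3 then frees the catechol to give 1-[2-iodo-3-(3,5-dimethoxyphenoxy)-4,6-dimethoxyphenoxy]-7,9-dimethoxydibenzofuran-2,3-diol F3. Its C–I bond should enter copper-mediated etherification (CuI, 1,10-phenanthroline, Cs2CO3, toluene, 70 °C) well below the temperature at which reduction of the halide competes, closing the dioxin to 22.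

3. Step 9. What may go wrong: over-substitution of the symmetric difluoride, or sluggish addition of the hindered, oxidation-prone phenoxide with loss of 11 under base. Fallback, setting out from 14 and 16 and returning at 17 (15 is bypassed): the order of the two ether formations is reversed. Difluoride 14 (in excess) is desymmetrised with 16 (K2CO3, MeCN, 0 °C) to 5-bromo-4-(3,5-dimethoxyphenoxy)-6-fluoroisophthalaldehyde F4, which is purified. The phenoxide of 11 is then added to the single remaining activated fluoride (Cs2CO3, DMSO, 60 °C), so that 11 is the limiting reagent and a second substitution is impossible.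

Further compounds
F1 | step 4 | racemic 4-(4,6-dimethoxybenzofuran-2-yl)-4-hydroxy-2,3-diisopropoxycyclobut-2-en-1-one | CC(C)OC1=C(OC(C)C)C(O)(c2cc3c(OC)cc(OC)cc3o2)C1=O
F2 | step 14 | 1-[2-iodo-3-(3,5-dimethoxyphenoxy)-4,6-dimethoxyphenoxy]-2,3-diisopropoxy-7,9-dimethoxydibenzofuran | COc1cc(OC)c(Oc2c(OC(C)C)c(OC(C)C)cc3oc4cc(OC)cc(OC)c4c23)c(I)c1Oc1cc(OC)cc(OC)c1
F3 | step 14 | 1-[2-iodo-3-(3,5-dimethoxyphenoxy)-4,6-dimethoxyphenoxy]-7,9-dimethoxydibenzofuran-2,3-diol | COc1cc(OC)c(Oc2c(O)c(O)cc3oc4cc(OC)cc(OC)c4c23)c(I)c1Oc1cc(OC)cc(OC)c1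
F4 | step 9 | 5-bromo-4-(3,5-dimethoxyphenoxy)-6-fluoroisophthalaldehyde | O=Cc1cc(C=O)c(Oc2cc(OC)cc(OC)c2)c(Br)c1F
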